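**Retrosynthetic overview**
1. The target (36) comes from bicyclic ether 33 by oxidation of C16 only. The oxolane O–C4–C5–C6–C7 of 33 is closed last, by a Re2O7-catalysed allylic transposition with transannular epoxide opening of the 14-membered epoxy allylic alcohol 31.
2. Enabling feature: C7 is the carbinol carbon of the 2-methylene allylic alcohol C19=C8–C7–OH and lies 1,4 to the tertiary epoxide carbon C4 across C5–C6. A 1,3-shift of oxygen (C7 to C19 and back) can therefore edit C7 before O7 attacks C4 from the rear. The (3R,4R) pattern of the target is that of an anti opening of a (3R,4S)-epoxide derived from a (Z)-C3=C4 olefin.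
3. The 14-membered carbocycle (first ring) is closed at C7–C8 by nickel-catalysed reductive macrocyclisation of seco ynal 29; the C7 configuration is left open on purpose.
4. Ynal 29 comes from (R)-limonene, which supplies C1, its side chain, C2–C3 and C11–C14 after ring cleavage. The (E)-C11=C12 olefin (alkyne carboalumination, Negishi coupling) gives C11/C12 by Shi epoxidation and hydrolysis with inversion; the (Z)-C3=C4 olefin (iodo-ylide Wittig, Negishi coupling) gives the epoxide by a second Shi epoxidation.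
5. Ring order: limonene ring cleaved, then 14-membered ring (step 16), then oxolane (step 17).

Key step: step 17

Remark: cembrane numbering is used throughout (C1 carries C15(=C17H2)–C16; C18, C19, C20 are the carbons on C4, C8, C12); the target is read as (1R,3R,4R,7S,11S,12R); compound 15 and both enantiomers of the Shi ketone are taken as commercial.

**Step 1**
Reactants: 1 (R)-(+)-limonene
Product: 4 (R)-limonen-10-ol, via allyllithium 2 (not isolated), via allylboronate 3 (not isolated)
Conditions: n-BuLi, TMEDA, rt; B(OMe)3, THF, −78 °C; H2O2, NaOH aq., 0 °C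
Reagents that add atoms: hydrogen peroxide, OO
Why: Allylic metalation at the isopropenyl methyl group, borylation and oxidative C–B to C–O conversion give the 2-substituted allyl alcohol; the allyl unit is symmetric, so no regioisomer can form, and the stereocentre (future C1) is not touched.

**Step 2**
Reactants: 4 (R)-limonen-10-ol
Product: 5 tert-butyldiphenylsilyl ether of 4
Conditions: TBDPSCl, imidazole, DMF, rt
Reagents that add atoms: tert-butyl(chloro)diphenylsilane, CC(C)(C)[Si](Cl)(c1ccccc1)c1ccccc1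
Why: Standard silylation of a primary alcohol gives a group that should survive bases, organoaluminium, dilute acid and the oxidations that follow.

**Step 3**
Reactants: 5 silyl ether
Product: 8 keto acetal, via methoxy hydroperoxide aldehyde 6 (not isolated), via methoxy hydroperoxide acetal 7 (not isolated)
Conditions: O3 (1 equiv), CH2Cl2/MeOH, −78 °C; TsOH·H2O, rt; NaHCO3; Me2S
Reagents that add atoms: ozone, [O-][O+]=O; methanol, CO
Why: Ozonolysis with differentiated termini: the electron-rich trisubstituted ring olefin is cleaved, the carbonyl oxide at the methyl-bearing carbon is trapped by methanol, the aldehyde is acetalised and Me2S releases the methyl ketone, while the 1,1-disubstituted olefin deactivated by the allylic oxygen should survive.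

**Step 4**
Reactants: 8 keto acetal
Product: 12 terminal alkyne, via lithium enolate 9 (not isolated), via enol phosphate 10 (not isolated), via lithium acetylide 11 (not isolated)
Conditions: LiN(i-Pr)2, THF, −78 °C; ClP(O)(OEt)2; LiN(i-Pr)2 (2.3 equiv), −78 °C to rt; H2O
Reagents that add atoms: none
Why: Methyl ketone to terminal alkyne through the kinetic enol phosphate and base-induced elimination (Negishi protocol); the former methyl carbon becomes C11.

**Step 5**
Reactants: 12 terminal alkyne
Product: 14 (E)-alkenyl iodide, via alkenylalane 13 (not isolated)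
Conditions: Me3Al, Cp2ZrCl2 (cat.), CH2Cl2, −20 to 0 °C; I2, THF, −30 °C
Reagents that add atoms: trimethylaluminium, C[Al](C)C; iodine, II
Why: Zirconium-catalysed syn carboalumination places methyl (C20) on C12 and aluminium on C11, and iodinolysis with retention fixes the (E)-geometry; the low temperature is chosen to spare the acetal.

**Step 6**
Reactants: 14 (E)-alkenyl iodide; 15 (4-bromobut-1-yn-1-yl)trimethylsilane
Product: 17 (E)-enyne, via alkylzinc bromide 16 (not isolated)
Conditions: 15, Zn, I2 (cat.), DMA, 70 °C; then 14, Pd(PPh3)4 (cat.), THF, rt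
Reagents that add atoms: none
Why: Negishi sp2–sp3 cross-coupling proceeds with retention of olefin geometry and brings in C8–C10 with C19 as a masked terminal alkyne.

**Step 7**
Reactants: 17 (E)-enyne
Product: 18 (11S,12S)-epoxide
Conditions: ent-Shi ketone (L-fructose-derived, 30 mol %), KHSO5, K2CO3, Bu4NHSO4, MeCN/DMM/aq. Na2B4O7 buffer, 0 °C
Reagents that add atoms: potassium peroxymonosulfate, [K+].[O-]S(=O)(=O)OO
Why: Shi asymmetric epoxidation through the spiro dioxirane transition state acts on the only trisubstituted olefin, and the L-series ketone should deliver oxygen to the face that gives the (11S,12S)-epoxide under reagent control.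

**Step 8**
Reactants: 18 (11S,12S)-epoxide
Product: 19 (11S,12R)-diol aldehyde
Conditions: HClO4 (dilute aq.), THF, 0 °C to rt
Reagents that add atoms: water, O
Why: Acid-catalysed epoxide hydrolysis: water attacks the protonated epoxide at the tertiary carbon C12 with inversion (borderline SN2), which sets (12R) beside the retained (11S) carbinol, and the same acid hydrolyses the dimethyl acetal to the C3 aldehyde.

**Step 9**
Reactants: 19 diol aldehyde
Product: 20 C11 acetate
Conditions: Ac2O, pyridine, DMAP (cat.), CH2Cl2, 0 °C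
Reagents that add atoms: acetic anhydride, CC(=O)OC(C)=O
Why: Acylation selects the secondary C11 hydroxyl over the tertiary C12 hydroxyl on steric grounds, and it is done here because no other secondary hydroxyl is present.

**Step 10**
Reactants: 20 acetate aldehyde
Product: 21 (Z)-alkenyl iodide
Conditions: EtPPh3I, n-BuLi, THF; I2, −78 °C; NaN(SiMe3)2, −20 °C; 20, −78 °C
Reagents that add atoms: ethyltriphenylphosphonium iodide, CC[P+](c1ccccc1)(c1ccccc1)c1ccccc1.[I-]; iodine, II
Why: Stork–Zhao-type Wittig olefination with the α-iodo ylide gives the (Z)-2-iodo-2-alkene (iodine cis to C2) by kinetic cis-oxaphosphetane formation, and the ylide is too weak a base to deprotonate the tertiary alcohol.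

**Step 11**
Reactants: 22 3-bromopropan-1-ol
Product: 23 (3-bromopropoxy)triethylsilane
Conditions: Et3SiCl, imidazole, CH2Cl2, 0 °C
Reagents that add atoms: chlorotriethylsilane, CC[Si](Cl)(CC)CC
Why: Standard silylation; the triethylsilyl ether is chosen because a primary triethylsilyl ether can later be oxidised directly to the aldehyde.

**Step 12**
Reactants: 21 (Z)-alkenyl iodide; 23 (3-bromopropoxy)triethylsilane
Product: 25 (3Z)-olefin, via alkylzinc bromide 24 (not isolated)
Conditions: 23, Zn, I2 (cat.), DMA, 70 °C; then 21, PdCl2(dppf) (cat.), THF, rt to 40 °C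
Reagents that add atoms: none
Why: Negishi coupling of a (Z)-alkenyl iodide with a primary alkylzinc reagent occurs with retention, so C5 ends up cis to C2 as the (3Z)-olefin requires.

**Step 13**
Reactants: 25 (3Z)-olefin
Product: 26 (3R,4S)-epoxide
Conditions: Shi ketone (D-fructose-derived, 30 mol %), KHSO5, K2CO3, Bu4NHSO4, MeCN/DMM/aq. Na2B4O7 buffer, 0 °C
Reagents that add atoms: potassium peroxymonosulfate, [K+].[O-]S(=O)(=O)OO
Why: Shi epoxidation of the only electron-rich trisubstituted olefin; by the spiro model the D-series ketone should make the CH carbon C3 (R), which gives the cis-(3R,4S)-epoxide under reagent control.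

**Step 14**
Reactants: 26 (3R,4S)-epoxide
Product: 27 terminal alkyne
Conditions: AgNO3 (cat.), 2,6-lutidine, acetone/H2O, rt
Reagents that add atoms: none
Why: Silver-catalysed protodesilylation of the alkynylsilane runs near neutrality and should leave acetate, epoxide and silyl ethers intact.

**Step 15**
Reactants: 27 terminal alkyne
Product: 29 seco ynal, via alkoxysulfonium chloride 28 (not isolated)
Conditions: (COCl)2, DMSO, CH2Cl2, −78 to −40 °C; Et3N, −78 to 0 °C
Reagents that add atoms: none
Why: Swern oxidation applied directly to the primary triethylsilyl ether: the sulfonium reagent displaces the silyl group, so the aldehyde forms without a free 4,5-epoxy alcohol that could cyclise too early.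

**Step 16**
Reactants: 29 seco ynal
Product: 31 macrocyclic epoxy allylic alcohol (both C7 epimers), via macrocyclic silyl ether 30 (not isolated)
Conditions: Ni(cod)2 (20 mol %), IPr (1,3-bis(2,6-diisopropylphenyl)imidazol-2-ylidene, 20 mol %), Et3SiH, THF, rt, slow addition, high dilution; then HF·pyridine, pyridine, THF, 0 °C
Reagents that add atoms: none
Why: Nickel-catalysed reductive ynal macrocyclisation: aldehyde and alkyne couple oxidatively at zerovalent nickel, the bulky carbene directs C–C bond formation to the substituted alkyne carbon C8 (exocyclic methylene), the silane turns the metallacycle over, and buffered fluoride frees the hydroxyl; C7 is not controlled and need not be.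

**Step 17**
Reactants: 31 macrocyclic epoxy allylic alcohol (both C7 epimers)
Product: 33 bicyclic ether, via primary allyl perrhenate 32 (not isolated)
Conditions: Re2O7 (5 mol %), CH2Cl2, rt
Reagents that add atoms: none
Why: Re2O7 esterifies the allylic hydroxyl, and the perrhenate undergoes reversible [3,3]-type 1,3-transposition through the primary allyl perrhenate 32 (C19–O, endocyclic C7=C8), so both C7 epimers of 31 interconvert and the C8=C19 methylene is restored whenever oxygen returns to C7. The closest known reaction type is the Re2O7-catalysed allylic alcohol transposition in which the transposed hydroxyl is trapped by a pendant epoxide. The oxolane closes by transannular 5-exo-tet attack of O7 on the acid-activated epoxide at the tertiary carbon C4, anti to the breaking C4–O bond. C4 is set by inversion of the (4S)-epoxide carbon from step 13 (giving 4R), C3 keeps its epoxide oxygen and configuration (3R), and C7 is selected dynamically, because only the (7S) epimer can bring O7 behind C4 while C8 and C3 stay on the same face of the new ring (cis-2,5 bridge spanned by the eight-atom chain C9 to C2), the (7R) epimer returning to the pool through 32. The step needs regioselectivity for C4 over C3 (tertiary centre, 5-exo over 6-endo), chemoselectivity over the C12 hydroxyl (it could only form a seven- or eight-membered ring) and no ionisation elsewhere (the C16 allyl silyl ether can only transpose onto itself). The product is a non-stabilised allylic ether and should not re-ionise.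

**Step 18**
Reactants: 33 bicyclic ether
Product: 34 C16 allylic alcohol
Conditions: HF·pyridine, pyridine, THF, rt
Reagents that add atoms: none
Why: Fluoride-mediated cleavage of the silyl ether under buffered conditions should leave the secondary acetate, the allylic ether and the free hydroxyls untouched.

**Step 19**
Reactants: 34 C16 allylic alcohol
Product: 35 enal
Conditions: MnO2, CH2Cl2, rt
Reagents that add atoms: none
Why: MnO2 oxidises only the allylic primary alcohol and leaves the non-allylic secondary C3 and tertiary C12 hydroxyls.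

**Step 20**
Reactants: 35 enal
Product: 36 target
Conditions: NaClO2, NaH2PO4, 2-methyl-2-butene, t-BuOH/H2O, 0 °C to rt
Reagents that add atoms: sodium chlorite, [Na+].[O-]Cl=O
Why: Pinnick oxidation converts the 2-substituted acrolein into the acrylic acid under buffered conditions without touching olefins, acetate or hydroxyls.

**Compound list**
1 | (R)-(+)-limonene | CC(=C)[C@@H]1CCC(C)=CC1 | starting material
2 | allyllithium of 1 (Li on the side-chain CH2, future C16) | [Li]CC(=C)[C@@H]1CCC(C)=CC1 | intermediate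
3 | dimethyl allylboronate (B(OMe)2 on future C16) | COB(OC)CC(=C)[C@@H]1CCC(C)=CC1 | intermediate
4 | (R)-limonen-10-ol, 2-[(1R)-4-methylcyclohex-3-en-1-yl]prop-2-en-1-ol | OCC(=C)[C@@H]1CCC(C)=CC1 | intermediate
5 | tert-butyldiphenylsilyl ether of 4 | CC(C)(C)[Si](OCC(=C)[C@@H]1CCC(C)=CC1)(c2ccccc2)c3ccccc3 | intermediate
6 | (1R)-methoxy hydroperoxide aldehyde (C3 aldehyde; C12 with CH3, OMe, OOH; C16 OTBDPS) | CC(C)(C)[Si](OCC(=C)[C@@H](CC=O)CCC(C)(OC)OO)(c1ccccc1)c2ccccc2 | intermediate
7 | methoxy hydroperoxide acetal (as 6, C3 as dimethyl acetal) | CC(C)(C)[Si](OCC(=C)[C@@H](CC(OC)OC)CCC(C)(OC)OO)(c1ccccc1)c2ccccc2 | intermediate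
8 | (1R)-keto acetal (C3 dimethyl acetal; C12 methyl ketone whose CH3 is the future C11) | CC(C)(C)[Si](OCC(=C)[C@@H](CC(OC)OC)CCC(C)=O)(c1ccccc1)c2ccccc2 | intermediate
9 | kinetic lithium enolate of 8 (C12=C11H2) | CC(C)(C)[Si](OCC(=C)[C@@H](CC(OC)OC)CCC(=C)O[Li])(c1ccccc1)c2ccccc2 | intermediate
10 | enol diethyl phosphate of 8 | CC(C)(C)[Si](OCC(=C)[C@@H](CC(OC)OC)CCC(=C)OP(=O)(OCC)OCC)(c1ccccc1)c2ccccc2 | intermediate
11 | lithium acetylide (C12≡C11–Li) | CC(C)(C)[Si](OCC(=C)[C@@H](CC(OC)OC)CCC#C[Li])(c1ccccc1)c2ccccc2 | intermediate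
12 | (1R)-terminal alkyne (C12≡C11H) | CC(C)(C)[Si](OCC(=C)[C@@H](CC(OC)OC)CCC#C)(c1ccccc1)c2ccccc2 | intermediate
13 | (E)-alkenyl dimethylalane (C12(CH3)=C11H–AlMe2) | CC(C)(C)[Si](OCC(=C)[C@@H](CC(OC)OC)CC/C(C)=C/[Al](C)C)(c1ccccc1)c2ccccc2 | intermediate
14 | (1R,11E)-alkenyl iodide (C12(C20H3)=C11H–I) | CC(C)(C)[Si](OCC(=C)[C@@H](CC(OC)OC)CC/C(C)=C/I)(c1ccccc1)c2ccccc2 | intermediate
15 | (4-bromobut-1-yn-1-yl)trimethylsilane | C[Si](C)(C)C#CCCBr | starting material
16 | [4-(trimethylsilyl)but-3-yn-1-yl]zinc bromide | C[Si](C)(C)C#CCC[Zn]Br | intermediate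
17 | (1R,11E)-enyne acetal (C11=C12 olefin, C8≡C19–SiMe3) | CC(C)(C)[Si](OCC(=C)[C@@H](CC(OC)OC)CC/C(C)=C/CCC#C[Si](C)(C)C)(c1ccccc1)c2ccccc2 | intermediate
18 | (1R,11S,12S)-11,12-epoxide of 17 | CC(C)(C)[Si](OCC(=C)[C@@H](CC(OC)OC)CC[C@]1(C)O[C@H]1CCC#C[Si](C)(C)C)(c2ccccc2)c3ccccc3 | intermediate
19 | (1R,11S,12R)-11,12-diol with C3 aldehyde | CC(C)(C)[Si](OCC(=C)[C@@H](CC=O)CC[C@@](C)(O)[C@@H](O)CCC#C[Si](C)(C)C)(c1ccccc1)c2ccccc2 | intermediate
20 | (1R,11S,12R)-11-acetate of 19 (12-OH free) | CC(C)(C)[Si](OCC(=C)[C@@H](CC=O)CC[C@@](C)(O)[C@@H](OC(C)=O)CCC#C[Si](C)(C)C)(c1ccccc1)c2ccccc2 | intermediate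
21 | (1R,3Z,11S,12R)-alkenyl iodide (C3H=C4(I)–C18H3) | CC(C)(C)[Si](OCC(=C)[C@@H](C/C=C(/C)I)CC[C@@](C)(O)[C@@H](OC(C)=O)CCC#C[Si](C)(C)C)(c1ccccc1)c2ccccc2 | intermediate
22 | 3-bromopropan-1-ol | OCCCBr | starting material
23 | (3-bromopropoxy)triethylsilane | CC[Si](CC)(CC)OCCCBr | intermediate
24 | [3-(triethylsilyloxy)propyl]zinc bromide | CC[Si](CC)(CC)OCCC[Zn]Br | intermediate
25 | (1R,3Z,11S,12R)-olefin with C5–C6–C7–OSiEt3 chain | CC(C)(C)[Si](OCC(=C)[C@@H](C/C=C(/C)CCCO[Si](CC)(CC)CC)CC[C@@](C)(O)[C@@H](OC(C)=O)CCC#C[Si](C)(C)C)(c1ccccc1)c2ccccc2 | intermediate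
26 | (1R,3R,4S,11S,12R)-3,4-epoxide of 25 | CC(C)(C)[Si](OCC(=C)[C@@H](C[C@H]1O[C@@]1(C)CCCO[Si](CC)(CC)CC)CC[C@@](C)(O)[C@@H](OC(C)=O)CCC#C[Si](C)(C)C)(c2ccccc2)c3ccccc3 | intermediate
27 | terminal alkyne (C8≡C19H) from 26 | CC(C)(C)[Si](OCC(=C)[C@@H](C[C@H]1O[C@@]1(C)CCCO[Si](CC)(CC)CC)CC[C@@](C)(O)[C@@H](OC(C)=O)CCC#C)(c2ccccc2)c3ccccc3 | intermediate
28 | alkoxydimethylsulfonium chloride at C7–O | CC(C)(C)[Si](OCC(=C)[C@@H](C[C@H]1O[C@@]1(C)CCCO[S+](C)C)CC[C@@](C)(O)[C@@H](OC(C)=O)CCC#C)(c2ccccc2)c3ccccc3.[Cl-] | intermediate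
29 | (1R,3R,4S,11S,12R)-seco ynal (C7 aldehyde, C8≡C19H) | CC(C)(C)[Si](OCC(=C)[C@@H](C[C@H]1O[C@@]1(C)CCC=O)CC[C@@](C)(O)[C@@H](OC(C)=O)CCC#C)(c2ccccc2)c3ccccc3 | intermediate
30 | 14-membered 7-O-triethylsilyl ether with 8(19)-methylene, both C7 epimers | CC(C)(C)[Si](OCC(=C)[C@@H]1CC[C@@](C)(O)[C@@H](OC(C)=O)CCC(=C)C(O[Si](CC)(CC)CC)CC[C@]2(C)O[C@@H]2C1)(c3ccccc3)c4ccccc4 | intermediate
31 | 14-membered epoxy allylic alcohol (1R,3R,4S,11S,12R), both C7 epimers | CC(C)(C)[Si](OCC(=C)[C@@H]1CC[C@@](C)(O)[C@@H](OC(C)=O)CCC(=C)C(O)CC[C@]2(C)O[C@@H]2C1)(c3ccccc3)c4ccccc4 | intermediate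
32 | primary allyl perrhenate (C7=C8 endocyclic, C19–O–ReO3) | CC(C)(C)[Si](OCC(=C)[C@@H]1CC[C@@](C)(O)[C@@H](OC(C)=O)CCC(CO[Re](=O)(=O)=O)=CCC[C@]2(C)O[C@@H]2C1)(c3ccccc3)c4ccccc4 | intermediate
33 | (1R,3R,4R,7S,11S,12R)-4,7-epoxy bicycle with C16 OTBDPS | CC(C)(C)[Si](OCC(=C)[C@@H]1CC[C@@](C)(O)[C@@H](OC(C)=O)CCC(=C)[C@@H]2CC[C@@](C)(O2)[C@H](O)C1)(c3ccccc3)c4ccccc4 | intermediate
34 | C16 primary allylic alcohol | OCC(=C)[C@@H]1CC[C@@](C)(O)[C@@H](OC(C)=O)CCC(=C)[C@@H]2CC[C@@](C)(O2)[C@H](O)C1 | intermediate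
35 | C16 enal | O=CC(=C)[C@@H]1CC[C@@](C)(O)[C@@H](OC(C)=O)CCC(=C)[C@@H]2CC[C@@](C)(O2)[C@H](O)C1 | intermediate
36 | target | C=C(C(=O)O)[C@@H]1CC[C@@](C)(O)[C@@H](OC(C)=O)CCC(=C)[C@@H]2CC[C@@](C)(O2)[C@H](O)C1 | target

**Total step count:** 20. **Longest linear sequence:** 19 steps (steps 1–10 and 12–20 from (R)-limonene).

**Steps most likely to fail**

Step 17 (key step). What may go wrong: direct acid-promoted reaction of the epoxide (hydride shift to a C3 ketone, or attack by the mismatched C7 epimer) may outrun the transposition, so that stereoconvergence is lost. Fallback, setting out from 31 and returning at 33: the C7 carbinol mixture is oxidised with Dess–Martin periodinane (NaHCO3, CH2Cl2) to the macrocyclic 2-methylene ketone F1. Reagent-controlled Corey–Bakshi–Shibata reduction ((R)-2-methyl-CBS-oxazaborolidine, catecholborane, toluene, −78 °C, the alkenyl group acting as the large substituent) should give the (7S)-alcohol F2. Catalytic camphorsulfonic acid in CH2Cl2 at 0 °C then effects the ordinary stereospecific 5-exo epoxide opening to 33.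

Step 16 (macrocyclisation). What may go wrong: intermolecular coupling to oligomers, C–C bond formation at the terminal alkyne carbon (endocyclic olefin, 15-membered ring) or plain hydrosilylation of the aldehyde may dominate. Fallback, setting out from 27 and returning at 31: Markovnikov hydrosilylation of the terminal alkyne (Et3SiH, [Cp*Ru(MeCN)3]PF6, CH2Cl2) gives the 2-(triethylsilyl)-1-alkene F3. Iododesilylation (N-iodosuccinimide, 2,6-lutidine, MeCN, 0 °C) gives the 2-iodo-1-alkene F4. Direct Swern oxidation of the primary triethylsilyl ether, as in step 15, gives the iodo aldehyde F5. Nozaki–Hiyama–Kishi macrocyclisation (CrCl2, NiCl2 cat., DMSO/THF, high dilution) closes C7–C8 and gives 31 directly as the free carbinols.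

Step 10 (iodo-ylide olefination). What may go wrong: decay of the iodo ylide before it meets the functionalised aldehyde (low conversion), erosion of the Z/E ratio, or base-induced acetyl migration. Fallback, setting out from 20 and returning at 25 (21 is bypassed): dichloro-olefination of 20 (PPh3, BrCCl3, MeCN) gives the 1,1-dichloroalkene F6. Palladium-catalysed trans-selective monomethylation (MeZnCl, PdCl2(DPEphos), THF/DMF) replaces the chloride trans to C2 and gives the (Z)-2-chloro-2-alkene F7. Second-stage Negishi coupling of F7 with alkylzinc bromide 24 (Pd(P(t-Bu)3)2, THF/DMA), with retention, gives 25.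

**Further compounds**
F1 | step 17 | macrocyclic 2-methylene ketone (C7 ketone, 8(19)-ene, 3,4-epoxide) | CC(C)(C)[Si](OCC(=C)[C@@H]1CC[C@@](C)(O)[C@@H](OC(C)=O)CCC(=C)C(=O)CC[C@]2(C)O[C@@H]2C1)(c3ccccc3)c4ccccc4
F2 | step 17 | (7S)-epoxy allylic alcohol | CC(C)(C)[Si](OCC(=C)[C@@H]1CC[C@@](C)(O)[C@@H](OC(C)=O)CCC(=C)[C@@H](O)CC[C@]2(C)O[C@@H]2C1)(c3ccccc3)c4ccccc4
F3 | step 16 | 2-(triethylsilyl)-1-alkene (C8(SiEt3)=C19H2, C7 OSiEt3) | CC(C)(C)[Si](OCC(=C)[C@@H](C[C@H]1O[C@@]1(C)CCCO[Si](CC)(CC)CC)CC[C@@](C)(O)[C@@H](OC(C)=O)CCC(=C)[Si](CC)(CC)CC)(c2ccccc2)c3ccccc3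
F4 | step 16 | 2-iodo-1-alkene (C8(I)=C19H2, C7 OSiEt3) | CC(C)(C)[Si](OCC(=C)[C@@H](C[C@H]1O[C@@]1(C)CCCO[Si](CC)(CC)CC)CC[C@@](C)(O)[C@@H](OC(C)=O)CCC(I)=C)(c2ccccc2)c3ccccc3
F5 | step 16 | iodo aldehyde (C7 aldehyde, C8(I)=C19H2) | CC(C)(C)[Si](OCC(=C)[C@@H](C[C@H]1O[C@@]1(C)CCC=O)CC[C@@](C)(O)[C@@H](OC(C)=O)CCC(I)=C)(c2ccccc2)c3ccccc3
F6 | step 10 | 1,1-dichloroalkene (C3H=C4Cl2) | CC(C)(C)[Si](OCC(=C)[C@@H](CC=C(Cl)Cl)CC[C@@](C)(O)[C@@H](OC(C)=O)CCC#C[Si](C)(C)C)(c1ccccc1)c2ccccc2
F7 | step 10 | (Z)-2-chloro-2-alkene (C3H=C4(Cl)–C18H3) | CC(C)(C)[Si](OCC(=C)[C@@H](C/C=C(/C)Cl)CC[C@@](C)(O)[C@@H](OC(C)=O)CCC#C[Si](C)(C)C)(c1ccccc1)c2ccccc2
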